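**Retrosynthetic overview**

1. Azaphilone D ⇒ core 8,8a‑diol + (R)‑3‑silyloxybutanoic acid (ester at C8–O, then desilylation); enal side chain ⇒ C3–CHO + formylmethylene ylide; C1 lactol ⇒ C1 lactone (hydride).
2. Core lactone ⇒ one dearomatising [3+3] annulation that makes C5–C6 and C8–C8a: a flat 4‑methyl‑2‑pyranone (ring B, from galactaric acid) + a lactic‑acid‑derived C6–C7–C8 unit (dioxolanone acyl donor, aldehyde masked as acetal).
3. Enabling feature: C5, C4a and C8a of the carbocycle are the 4‑methyl carbon, C4 and C3 of a 2‑pyranone, i.e. the γ‑ and α‑ends of a dienolate vinylogous to the lactone C1=O; C6–C7–C8 is a 1,3‑dioxygenated C3 chain (acyl / carbinol / aldehyde level).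
4. Ring order: pyran ring (ring B) first, as the heteroarene; carbocycle (ring A) second, in the key step, which converts ring B into the sp3‑rich half of the target.
5. Stereochemistry: C7 bought ((R)‑lactic acid, self‑regeneration); C8 and C8a relayed from C7 in the key step; C1 thermodynamic; the ester carbinol centre bought.

Key step: step 9

Remark 1: ring atoms are numbered as in the isochromene skeleton of the target (O2, C1, C3, C4, C4a, C5–C8, C8a).
Remark 2: the hemiacetal centre C1 is taken to be configurationally labile, with the (1R) anomer of the natural product as the thermodynamic one; compounds 15–19 and 23 are carried as C1 epimer mixtures (15 also as a C6 epimer mixture).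

**Route**

Step 1
Reactants: 1 galactaric acid (mucic acid)
Product: 2 3‑acetoxy‑2‑oxo‑2H‑pyran‑6‑carboxylic acid
Conditions: Ac2O, H2SO4 (cat.), 100 °C
Reagents that add atoms: acetic anhydride, CC(=O)OC(C)=O
Why: acid‑promoted acetylative dehydration and lactonisation of the aldaric acid is the known entry to 3‑oxygenated 2‑pyranone‑6‑carboxylic acids, and all stereocentres of 1 are erased.

Step 2
Reactants: 2 3‑acetoxy‑2‑oxo‑2H‑pyran‑6‑carboxylic acid
Product: 3 methyl 3‑hydroxy‑2‑oxo‑2H‑pyran‑6‑carboxylate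
Conditions: MeOH, H2SO4 (cat.), reflux
Reagents that add atoms: methanol, CO
Why: Fischer esterification, with methanolysis of the enol acetate under the same conditions.

Step 3
Reactants: 3 methyl 3‑hydroxy‑2‑oxo‑2H‑pyran‑6‑carboxylate
Product: 4 methyl 4‑bromo‑3‑hydroxy‑2‑oxo‑2H‑pyran‑6‑carboxylate
Conditions: NBS, MeCN, 0 °C → rt
Reagents that add atoms: N‑bromosuccinimide, O=C1CCC(=O)N1Br
Why: electrophilic bromination of the enol should go ortho to the hydroxyl (C4), since C5 is deactivated by the adjacent ester‑bearing carbon.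

Step 4
Reactants: 4 methyl 4‑bromo‑3‑hydroxy‑2‑oxo‑2H‑pyran‑6‑carboxylate
Product: 5 methyl 4‑bromo‑3‑(naphthalen‑2‑ylmethoxy)‑2‑oxo‑2H‑pyran‑6‑carboxylate
Conditions: 2‑(bromomethyl)naphthalene, K2CO3, DMF, rt
Reagents that add atoms: 2‑(bromomethyl)naphthalene, BrCc1ccc2ccccc2c1
Why: Williamson O‑alkylation of the acidic enolic hydroxyl gives an ether that survives base and silyl triflate and is removable later with DDQ.

Step 5
Reactants: 5 methyl 4‑bromo‑3‑(naphthalen‑2‑ylmethoxy)‑2‑oxo‑2H‑pyran‑6‑carboxylate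
Product: 6 methyl 4‑methyl‑3‑(naphthalen‑2‑ylmethoxy)‑2‑oxo‑2H‑pyran‑6‑carboxylate
Conditions: SnMe4, Pd(PPh3)4 (cat.), toluene, 100 °C
Reagents that add atoms: tetramethylstannane, C[Sn](C)(C)C
Why: Stille coupling at the activated β‑bromo‑enoate C–Br bond with zerovalent palladium under neutral conditions, as is known for bromo‑2‑pyranones.

Step 6
Reactants: 7 (R)‑lactic acid
Product: 8 (2R,5R)‑2‑tert‑butyl‑5‑methyl‑1,3‑dioxolan‑4‑one (cis)
Conditions: pivalaldehyde, p‑TsOH (cat.), pentane, reflux (Dean–Stark); crystallisation at −78 °C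
Reagents that add atoms: pivalaldehyde, CC(C)(C)C=O
Why: Seebach acetalisation of the hydroxy acid; the lactate centre is untouched and the cis acetal centre is favoured and purified by crystallisation.

Step 7
Reactants: 8 (2R,5R)‑2‑tert‑butyl‑5‑methyl‑1,3‑dioxolan‑4‑one
Product: 9 (2R,5S)‑2‑tert‑butyl‑5‑methyl‑4‑oxo‑1,3‑dioxolane‑5‑carbaldehyde
Conditions: LiN(i‑Pr)2, THF, −78 °C; HCO2Me, −78 °C; AcOH, −78 °C
Reagents that add atoms: methyl formate, COC=O
Why: Claisen‑type C‑formylation of the lithium enolate (self‑regeneration of stereocentres), in which the electrophile enters anti to the tert‑butyl group and so sets the quaternary centre that becomes C7.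

Step 8
Reactants: 9 (2R,5S)‑2‑tert‑butyl‑5‑methyl‑4‑oxo‑1,3‑dioxolane‑5‑carbaldehyde
Product: 10 (2R,5S)‑5‑[bis(naphthalen‑2‑ylmethoxy)methyl]‑2‑tert‑butyl‑5‑methyl‑1,3‑dioxolan‑4‑one
Conditions: naphthalen‑2‑ylmethanol (2.5 equiv), CSA (cat.), benzene, reflux (Dean–Stark)
Reagents that add atoms: naphthalen‑2‑ylmethanol, OCc1ccc2ccccc2c1
Why: acid‑catalysed acetalisation of the non‑enolisable aldehyde; naphthylmethyl is chosen because its oxocarbenium ion should not fragment, as a 4‑methoxybenzyl one would, and it is later cleaved with DDQ.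

Step 9
Reactants: 6 methyl 4‑methyl‑3‑(naphthalen‑2‑ylmethoxy)‑2‑oxo‑2H‑pyran‑6‑carboxylate; 10 (2R,5S)‑5‑[bis(naphthalen‑2‑ylmethoxy)methyl]‑2‑tert‑butyl‑5‑methyl‑1,3‑dioxolan‑4‑one
Product: 14 methyl (7S,8S,8aS)‑7‑hydroxy‑7‑methyl‑8,8a‑bis(naphthalen‑2‑ylmethoxy)‑1,6‑dioxo‑6,7,8,8a‑tetrahydro‑1H‑isochromene‑3‑carboxylate, via dilithium enolate‑alkoxide 11 (not isolated), via silyl dienol ether 12 (not isolated), via trimethylsilyl ether 13 (not isolated)
Conditions: LiN(SiMe3)2 (2.2 equiv), THF, −78 °C; 10, −78 → −20 °C; CH2Cl2, Me3SiOTf (5 equiv), −78 → −20 °C; 1 M HCl, THF, 0 °C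
Reagents that add atoms: none
Why: Proposed new method: LiN(SiMe3)2 removes a proton from the 4‑methyl group of 6 (vinylogous to the lactone C=O), and the exocyclic carbanion, which keeps the pyranone aromatic, is acylated by the acylal‑type lactone carbonyl of 10 with loss of pivalaldehyde (C5–C6; Claisen‑type lateral acylation as known for lithiated methyl‑2‑pyranones) to give 11; Me3SiOTf then silylates 11 to the dienol ether 12 and ionises the acetal, and the oxocarbenium ion is attacked by the γ‑carbon of the dienol ether, the pyranone C3 (C8–C8a), the closest known reaction type being the vinylogous Mukaiyama addition of silyl dienol ethers to acetals, with dearomatising precedent in 2‑silyloxyfuran additions. The carbocycle closes in a 6‑(enolendo)‑exo‑trig mode; attack through C5 would give a four‑membered ring, and silyl transfer makes the closure irreversible, which a lithium aldolate of this stabilised enolate would not be. C8 is set by the bought centre C7: in the half‑chair transition state the C7–OSiMe3 bond is pseudo‑axial and the C8 oxocarbenium C–O bond lies anti to it (Cornforth/polar Felkin–Anh, non‑chelating silicon), so C8–O should end trans to C7–O. C8a follows from ring geometry: C1 must stay in the plane of the conjugated pyran ring, so the C8a–O bond becomes pseudo‑axial, on the face of C7–O and anti to C8–O, which is the 7,8‑trans/8,8a‑trans array of the target. The step needs γ‑selective acylation (secured by retention of pyranone aromaticity), acyl‑over‑acetal chemoselectivity (the acetal is inert to the carbanion) and a non‑chelating promoter (the silyl triflate); 1 M HCl finally cleaves the tertiary silyl ether of 13.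

Step 10
Reactants: 14 methyl (7S,8S,8aS)‑7‑hydroxy‑7‑methyl‑8,8a‑bis(naphthalen‑2‑ylmethoxy)‑1,6‑dioxo‑6,7,8,8a‑tetrahydro‑1H‑isochromene‑3‑carboxylate
Product: 15 3‑(hydroxymethyl)‑7‑methyl‑8,8a‑bis(naphthalen‑2‑ylmethoxy)‑6,7,8,8a‑tetrahydro‑1H‑isochromene‑1,6,7‑triol (C7, C8, C8a as in 14)
Conditions: i‑Bu2AlH (excess), CH2Cl2, −78 °C; aq. KNaC4H4O6
Reagents that add atoms: none
Why: hydride reduction should take the ketone to the alcohol, the ester to the primary alcohol and the enol lactone to the lactol, whose aluminium hemiacetal is held at −78 °C by chelation to the C8a oxygen (precedent: i‑Bu2AlH reduction of enol δ‑lactones to 2‑hydroxydihydropyrans); the new centres C1 and C6 are not controlled and are lost or equilibrated later.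

Step 11
Reactants: 15 lactol triol
Product: 16 1,7‑dihydroxy‑7‑methyl‑8,8a‑bis(naphthalen‑2‑ylmethoxy)‑6‑oxo‑6,7,8,8a‑tetrahydro‑1H‑isochromene‑3‑carbaldehyde
Conditions: MnO2, CH2Cl2, rt
Reagents that add atoms: none
Why: MnO2 oxidises only the two allylic alcohols (C6–OH to the dienone, C3–CH2OH to the aldehyde) and should leave the lactol and the tertiary alcohol untouched.

Step 12
Reactants: 16 lactol keto aldehyde
Product: 17 1‑[(tert‑butyldimethylsilyl)oxy]‑7‑hydroxy‑7‑methyl‑8,8a‑bis(naphthalen‑2‑ylmethoxy)‑6‑oxo‑6,7,8,8a‑tetrahydro‑1H‑isochromene‑3‑carbaldehyde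
Conditions: TBSCl, imidazole, DMF, 0 °C
Reagents that add atoms: tert‑butyldimethylsilyl chloride, CC(C)(C)[Si](C)(C)Cl
Why: silylation of the lactol hydroxyl under non‑acidic conditions masks the latent C1 aldehyde before the Wittig step; the tertiary C7 hydroxyl does not react with the silyl chloride.

Step 13
Reactants: 17 silyl lactol aldehyde
Product: 18 (E)‑3‑[1‑[(tert‑butyldimethylsilyl)oxy]‑7‑hydroxy‑7‑methyl‑8,8a‑bis(naphthalen‑2‑ylmethoxy)‑6‑oxo‑6,7,8,8a‑tetrahydro‑1H‑isochromen‑3‑yl]prop‑2‑enal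
Conditions: Ph3P=CHCHO, toluene, 60 °C
Reagents that add atoms: (triphenylphosphoranylidene)acetaldehyde, O=CC=P(c1ccccc1)(c1ccccc1)c1ccccc1
Why: Wittig olefination with the stabilised formylmethylene ylide, which is (E)‑selective and reacts with the aldehyde but not with the hindered dienone.

Step 14
Reactants: 18 bis(naphthylmethyl) ether enal
Product: 19 (E)‑3‑[1‑[(tert‑butyldimethylsilyl)oxy]‑7,8,8a‑trihydroxy‑7‑methyl‑6‑oxo‑6,7,8,8a‑tetrahydro‑1H‑isochromen‑3‑yl]prop‑2‑enal
Conditions: DDQ, CH2Cl2/pH 7 buffer, rt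
Reagents that add atoms: none
Why: oxidative cleavage of both 2‑naphthylmethyl ethers by DDQ in wet solvent, a known deprotection that tolerates electron‑poor alkenes and silyl ethers.

Step 15
Reactants: 20 methyl (R)‑3‑hydroxybutanoate
Product: 21 methyl (R)‑3‑[(tert‑butyldimethylsilyl)oxy]butanoate
Conditions: TBSCl, imidazole, DMF, rt
Reagents that add atoms: tert‑butyldimethylsilyl chloride, CC(C)(C)[Si](C)(C)Cl
Why: standard silylation of the secondary alcohol; the bought stereocentre is not touched.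

Step 16
Reactants: 21 methyl (R)‑3‑[(tert‑butyldimethylsilyl)oxy]butanoate
Product: 22 (R)‑3‑[(tert‑butyldimethylsilyl)oxy]butanoic acid
Conditions: LiOH, THF/H2O, rt; 1 M HCl
Reagents that add atoms: lithium hydroxide, [Li+].[OH-]
Why: saponification of the methyl ester under conditions that leave the secondary silyl ether in place.

Step 17
Reactants: 19 core triol; 22 (R)‑3‑[(tert‑butyldimethylsilyl)oxy]butanoic acid
Product: 23 8‑O‑[(R)‑3‑[(tert‑butyldimethylsilyl)oxy]butanoyl] ester of 19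
Conditions: 2,4,6‑trichlorobenzoyl chloride, Et3N, THF; then 19, DMAP, toluene, rt
Reagents that add atoms: none
Why: Yamaguchi esterification, selective because C8–OH is the only secondary hydroxyl (C7–OH and C8a–OH are tertiary, C1–O is silylated); no stereocentre is touched.

Step 18
Reactants: 23 bis‑silyl ester
Product: 24 Azaphilone D
Conditions: HF·pyridine, pyridine/THF, 0 °C → rt
Reagents that add atoms: none
Why: fluoride cleavage of the anomeric and the secondary silyl ether; the freed hemiacetal should equilibrate to the (1R) anomer.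

**Compound list**

1 | galactaric acid (mucic acid) | OC(=O)[C@H](O)[C@@H](O)[C@@H](O)[C@H](O)C(=O)O | starting material
2 | 3‑acetoxy‑2‑oxo‑2H‑pyran‑6‑carboxylic acid | CC(=O)OC1=CC=C(C(=O)O)OC1=O | intermediate
3 | methyl 3‑hydroxy‑2‑oxo‑2H‑pyran‑6‑carboxylate | COC(=O)C1=CC=C(O)C(=O)O1 | intermediate
4 | methyl 4‑bromo‑3‑hydroxy‑2‑oxo‑2H‑pyran‑6‑carboxylate | COC(=O)C1=CC(Br)=C(O)C(=O)O1 | intermediate
5 | methyl 4‑bromo‑3‑(naphthalen‑2‑ylmethoxy)‑2‑oxo‑2H‑pyran‑6‑carboxylate | COC(=O)C1=CC(Br)=C(OCc2ccc3ccccc3c2)C(=O)O1 | intermediate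
6 | methyl 4‑methyl‑3‑(naphthalen‑2‑ylmethoxy)‑2‑oxo‑2H‑pyran‑6‑carboxylate | COC(=O)C1=CC(C)=C(OCc2ccc3ccccc3c2)C(=O)O1 | intermediate
7 | (R)‑lactic acid | C[C@@H](O)C(=O)O | starting material
8 | (2R,5R)‑2‑tert‑butyl‑5‑methyl‑1,3‑dioxolan‑4‑one | C[C@H]1O[C@@H](C(C)(C)C)OC1=O | intermediate
9 | (2R,5S)‑2‑tert‑butyl‑5‑methyl‑4‑oxo‑1,3‑dioxolane‑5‑carbaldehyde | C[C@@]1(C=O)O[C@@H](C(C)(C)C)OC1=O | intermediate
10 | (2R,5S)‑5‑[bis(naphthalen‑2‑ylmethoxy)methyl]‑2‑tert‑butyl‑5‑methyl‑1,3‑dioxolan‑4‑one | C[C@@]1(C(OCc2ccc3ccccc3c2)OCc2ccc3ccccc3c2)O[C@@H](C(C)(C)C)OC1=O | intermediate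
11 | dilithium enolate‑alkoxide of methyl 4‑[(3S)‑3‑hydroxy‑3‑methyl‑4,4‑bis(naphthalen‑2‑ylmethoxy)‑2‑oxobutyl]‑3‑(naphthalen‑2‑ylmethoxy)‑2‑oxo‑2H‑pyran‑6‑carboxylate | COC(=O)C1=CC(C=C(O[Li])[C@@](C(OCc2ccc3ccccc3c2)OCc2ccc3ccccc3c2)(C)O[Li])=C(OCc2ccc3ccccc3c2)C(=O)O1 | intermediate (not isolated)
12 | bis(trimethylsilyl) derivative of 11 (silyl dienol ether, C7 silyl ether) | COC(=O)C1=CC(C=C(O[Si](C)(C)C)[C@@](C(OCc2ccc3ccccc3c2)OCc2ccc3ccccc3c2)(C)O[Si](C)(C)C)=C(OCc2ccc3ccccc3c2)C(=O)O1 | intermediate (not isolated)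
13 | 7‑O‑trimethylsilyl ether of 14 | O(Cc1ccc2ccccc2c1)[C@@H]3[C@@]4(OCc5ccc6ccccc6c5)C(=CC(=O)[C@@]3(C)O[Si](C)(C)C)C=C(C(=O)OC)OC4=O | intermediate (not isolated)
14 | methyl (7S,8S,8aS)‑7‑hydroxy‑7‑methyl‑8,8a‑bis(naphthalen‑2‑ylmethoxy)‑1,6‑dioxo‑6,7,8,8a‑tetrahydro‑1H‑isochromene‑3‑carboxylate | O(Cc1ccc2ccccc2c1)[C@@H]3[C@@]4(OCc5ccc6ccccc6c5)C(=CC(=O)[C@@]3(C)O)C=C(C(=O)OC)OC4=O | intermediate
15 | 3‑(hydroxymethyl)‑7‑methyl‑8,8a‑bis(naphthalen‑2‑ylmethoxy)‑6,7,8,8a‑tetrahydro‑1H‑isochromene‑1,6,7‑triol (C7, C8, C8a as in 14; C1 and C6 epimers) | O(Cc1ccc2ccccc2c1)[C@@H]3[C@@]4(OCc5ccc6ccccc6c5)C(=CC(O)[C@@]3(C)O)C=C(CO)OC4O | intermediate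
16 | 1,7‑dihydroxy‑7‑methyl‑8,8a‑bis(naphthalen‑2‑ylmethoxy)‑6‑oxo‑6,7,8,8a‑tetrahydro‑1H‑isochromene‑3‑carbaldehyde (C1 epimers) | O(Cc1ccc2ccccc2c1)[C@@H]3[C@@]4(OCc5ccc6ccccc6c5)C(=CC(=O)[C@@]3(C)O)C=C(C=O)OC4O | intermediate
17 | 1‑O‑tert‑butyldimethylsilyl ether of 16 | O(Cc1ccc2ccccc2c1)[C@@H]3[C@@]4(OCc5ccc6ccccc6c5)C(=CC(=O)[C@@]3(C)O)C=C(C=O)OC4O[Si](C)(C)C(C)(C)C | intermediate
18 | (E)‑3‑[1‑(silyloxy)‑7‑hydroxy‑7‑methyl‑8,8a‑bis(naphthalen‑2‑ylmethoxy)‑6‑oxo‑6,7,8,8a‑tetrahydro‑1H‑isochromen‑3‑yl]prop‑2‑enal | O(Cc1ccc2ccccc2c1)[C@@H]3[C@@]4(OCc5ccc6ccccc6c5)C(=CC(=O)[C@@]3(C)O)C=C(/C=C/C=O)OC4O[Si](C)(C)C(C)(C)C | intermediate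
19 | (E)‑3‑[1‑(silyloxy)‑7,8,8a‑trihydroxy‑7‑methyl‑6‑oxo‑6,7,8,8a‑tetrahydro‑1H‑isochromen‑3‑yl]prop‑2‑enal (7S,8R,8aS) | O[C@@H]1[C@@]2(O)C(=CC(=O)[C@@]1(C)O)C=C(/C=C/C=O)OC2O[Si](C)(C)C(C)(C)C | intermediate
20 | methyl (R)‑3‑hydroxybutanoate | C[C@@H](O)CC(=O)OC | starting material
21 | methyl (R)‑3‑[(tert‑butyldimethylsilyl)oxy]butanoate | C[C@@H](O[Si](C)(C)C(C)(C)C)CC(=O)OC | intermediate
22 | (R)‑3‑[(tert‑butyldimethylsilyl)oxy]butanoic acid | C[C@@H](O[Si](C)(C)C(C)(C)C)CC(=O)O | intermediate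
23 | 8‑O‑[(R)‑3‑(silyloxy)butanoyl] ester of 19 | C[C@@H](O[Si](C)(C)C(C)(C)C)CC(=O)O[C@@H]1[C@@]2(O)C(=CC(=O)[C@@]1(C)O)C=C(/C=C/C=O)OC2O[Si](C)(C)C(C)(C)C | intermediate
24 | Azaphilone D, (1R,7S,8R,8aS)‑1,7,8a‑trihydroxy‑7‑methyl‑6‑oxo‑3‑[(1E)‑3‑oxoprop‑1‑en‑1‑yl]‑6,7,8,8a‑tetrahydro‑1H‑isochromen‑8‑yl (3R)‑3‑hydroxybutanoate | C[C@@H](O)CC(=O)O[C@@H]1[C@@]2(O)C(=CC(=O)[C@@]1(C)O)C=C(/C=C/C=O)O[C@H]2O | target

**Step count**

Total steps: 18. Longest linear sequence: 13 steps (1–5, 9–14, 17, 18).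

**Steps most likely to fail**

1. Step 9 (proposed new method). What may go wrong: acylation at the neopentyl lactone carbonyl of 10 may be too slow, so that the lithiated pyranone decays, adds to the released pivalaldehyde, or the enolate opens the pyranone by O‑acyl transfer. In the second stage the oxocarbenium ion may be captured intermolecularly, or the ring may close with the wrong facial sense. Fallback (bonds made one at a time by individually known reaction types; sets out from 6 and 10, comes back at 14): lateral acylation alone (LiN(SiMe3)2, THF, −78 → −20 °C, AcOH quench), a known reaction of lithiated methyl‑2‑pyranones, should give after loss of pivalaldehyde the hydroxy ketone methyl 4‑[(3S)‑3‑hydroxy‑3‑methyl‑4,4‑bis(naphthalen‑2‑ylmethoxy)‑2‑oxobutyl]‑3‑(naphthalen‑2‑ylmethoxy)‑2‑oxo‑2H‑pyran‑6‑carboxylate F1, which is purified. Its silyl dienol ether is then formed under soft‑enolisation conditions (Me3SiOTf, Et3N, CH2Cl2, −78 °C) and closed onto the acetal with BF3·OEt2 in a separate intramolecular vinylogous Mukaiyama addition; 1 M HCl then gives 14.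

2. Step 10. What may go wrong: the aluminium hemiacetal at C1 may collapse with expulsion of the C3 enolate, leading to ring opening and over‑reduction to the primary alcohol. Fallback (sets out from 14, comes back at 15): reductive acetylation. i‑Bu2AlH at −78 °C, followed in the same flask by Ac2O, pyridine and DMAP at −78 °C, traps the aluminium hemiacetal as the anomeric acetate before it can open and acetylates the two other new alkoxides, giving the 1,6‑di‑O‑acetyl‑3‑(acetoxymethyl) triacetate F2. K2CO3 in MeOH then removes the three acetyl groups and gives 15.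

3. Step 7. What may go wrong: retro‑Claisen loss of the formyl group from the non‑enolisable β‑formyl lactone on warming or on quench, or incomplete C‑formylation. Fallback (sets out from 8, comes back at 9): hydroxymethylation of the same lithium enolate with monomeric formaldehyde (aldol addition, again anti to tert‑butyl) gives (2R,5S)‑2‑tert‑butyl‑5‑(hydroxymethyl)‑5‑methyl‑1,3‑dioxolan‑4‑one F3. Swern or Dess–Martin oxidation then gives 9.

**Further compounds**

F1 | step 9 | methyl 4‑[(3S)‑3‑hydroxy‑3‑methyl‑4,4‑bis(naphthalen‑2‑ylmethoxy)‑2‑oxobutyl]‑3‑(naphthalen‑2‑ylmethoxy)‑2‑oxo‑2H‑pyran‑6‑carboxylate | COC(=O)C1=CC(CC(=O)[C@@](C(OCc2ccc3ccccc3c2)OCc2ccc3ccccc3c2)(C)O)=C(OCc2ccc3ccccc3c2)C(=O)O1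
F2 | step 10 | 1,6‑di‑O‑acetyl‑3‑(acetoxymethyl) derivative of 15 (triacetate) | O(Cc1ccc2ccccc2c1)[C@@H]3[C@@]4(OCc5ccc6ccccc6c5)C(=CC(OC(C)=O)[C@@]3(C)O)C=C(COC(C)=O)OC4OC(C)=O
F3 | step 7 | (2R,5S)‑2‑tert‑butyl‑5‑(hydroxymethyl)‑5‑methyl‑1,3‑dioxolan‑4‑one | C[C@@]1(CO)O[C@@H](C(C)(C)C)OC1=O
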